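## Retrosynthetic overview
1. Sarcrassin D (**17**) ⇐ intramolecular Horner–Wadsworth–Emmons (HWE) closure of the 14-membered carbocycle (last ring). A γ-phosphono-enoate reacts with the isopropyl ketone to form the Cb=Cc alkene.
2. Ketone **16** ⇐ Carroll [3,3] decarboxylative Claisen rearrangement of the β-ketoester of a 7-membered Baylis–Hillman-type allylic alcohol. This forms the Cd–Ce bond, puts the C2a=Cf alkene into the lactone ring, and fixes its geometry.
3. The 7-membered lactone forms first, by intramolecular Morita–Baylis–Hillman (IMBH) cyclisation of an acrylate on the tertiary Cq–OH onto an aldehyde (from prenyl cleavage). Cross-metathesis of the α-methylene ester builds the (E)-C1=Ca enoate and the allylic phosphonate.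
4. Everything comes from (S)-linalool: Wacker oxidation, dianion alkylation, then hydroxyl-directed reduction sets C4′(R) from Cq(S).

Assumption: Me4NBH(OAc)3 reduction of the α-hydroxy ketone gives the anti-diol (5R,6S), and the metathesis and HWE steps favour the (E)-alkenes required in **17**.

## Route

**Step 1**
Reactants: **1** (S)-linalool
Product: **2** (3S)-3-hydroxy-3,7-dimethyloct-6-en-2-one
Conditions: PdCl2 (10 mol%), CuCl, O2, DMF/H2O 7:1, rt
Reagents that add atoms: water, O (supplies the ketone O)
Why: Wacker–Tsuji oxidation is Markovnikov-selective at the terminal vinyl group and leaves the trisubstituted alkene alone. Cq is untouched.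

**Step 2**
Reactants: **2**, **3** methyl 2-(bromomethyl)acrylate
Product: **4** methyl (6S)-6-hydroxy-6,10-dimethyl-2-methylidene-5-oxoundec-9-enoate
Conditions: LDA (2.3 equiv), THF, −78 → −20 °C; then **3**
Reagents that add atoms: methyl 2-(bromomethyl)acrylate, C=C(CBr)C(=O)OC
Why: Only the methyl side of the ketol is enolisable (the other side is quaternary). The dianion does an allylic SN2 alkylation, installing C2′ and the α-methylene ester (C1=CaH2) in one step.

**Step 3**
Reactants: **4**
Product: **5** methyl (5R,6S)-5,6-dihydroxy-6,10-dimethyl-2-methylideneundec-9-enoate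
Conditions: Me4NBH(OAc)3, MeCN/AcOH 1:1, −20 °C → 0 °C; crude used at once
Reagents that add atoms: none
Why: Evans–Saksena hydroxyl-directed reduction. The tertiary OH delivers hydride through a cyclic acyloxyborohydride on the face syn to the smaller methyl group, giving the anti-diol. This sets C5 (R) relative to C6 (S), so the stereocentre is controlled by a centre that was bought. The acrylate survives.

**Step 4**
Reactants: **5**, **6** acetic anhydride
Product: **7** methyl (5R,6S)-5-acetoxy-6-hydroxy-6,10-dimethyl-2-methylideneundec-9-enoate
Conditions: Ac2O (1.5 equiv), pyridine, DMAP (cat.), CH2Cl2, 0 °C → rt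
Reagents that add atoms: acetic anhydride, CC(=O)OC(C)=O
Why: The secondary OH is acetylated selectively over the hindered tertiary OH. This installs the target OAc and prevents δ-lactonisation onto the ester.

**Step 5**
Reactants: **7**, **8** diethyl allylphosphonate
Product: **9** methyl (2E)-2-[(3R,4S)-3-acetoxy-4-hydroxy-4,8-dimethylnon-7-en-1-yl]-4-(diethoxyphosphoryl)but-2-enoate
Conditions: Hoveyda–Grubbs II (8 mol%), **8** (5 equiv), CH2Cl2, 40 °C
Reagents that add atoms: diethyl allylphosphonate, C=CCP(=O)(OCC)OCC
Why: Cross-metathesis of the 1,1-disubstituted acrylate with the terminal alkene releases ethylene. It gives the thermodynamic (E)-trisubstituted enoate, with CO2Me trans to CH2P, as required at C1=Ca. The hindered prenyl alkene is a poor partner.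

**Step 6**
Reactants: **9**, **10** acryloyl chloride
Product: **11** the Cq-O-acrylate of **9**
Conditions: acryloyl chloride (3 equiv), Et3N, DMAP (cat.), BHT, CH2Cl2, 0 °C → rt
Reagents that add atoms: acryloyl chloride, C=CC(=O)Cl
Why: Acylation of the tertiary alcohol installs the tethered acrylate for the lactone-forming MBH step. Cq is not affected.

**Step 7**
Reactants: **11**
Product: **12** the aldehyde (Cq–CH2CH2CHO) derived from **11**
Conditions: OsO4 (5 mol%), NaIO4 (4 equiv), 2,6-lutidine, dioxane/H2O 3:1, rt
Reagents that add atoms: sodium periodate, [Na+].[O-]I(=O)(=O)=O (supplies the aldehyde O)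
Why: Lemieux–Johnson cleavage is chemoselective for the electron-rich trisubstituted prenyl alkene over the electron-poor enoate and acrylate. Acetone is lost.

**Step 8**
Reactants: **12**
Product: **13** the 7-membered α-methylene-β-hydroxy lactone with the (2E) enoate-phosphonate side chain (Cf-OH as epimeric mixture)
Conditions: DABCO (1.0 equiv), MeCN, 0.05 M, rt, 3 d
Reagents that add atoms: none
Why: Intramolecular Morita–Baylis–Hillman reaction. DABCO adds to the acrylate β-carbon and the enolate attacks the aldehyde, closing the 7-membered lactone. The new carbinol stereocentre is destroyed in step 10, so the epimeric mixture is carried forward.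

**Step 9**
Reactants: **13**, **14** methyl isobutyrylacetate
Product: **15** the 4-methyl-3-oxopentanoate (β-ketoester) of the ring allylic alcohol
Conditions: **14** (5 equiv), DMAP (0.2 equiv), toluene, reflux, MeOH removed
Reagents that add atoms: methyl isobutyrylacetate, CC(C)C(=O)CC(=O)OC
Why: Transesterification proceeds through an acylketene and acylates the secondary allylic OH.

**Step 10 (key step)**
Reactants: **15**
Product: **16** the lactone-ketone: 2-methyl-6-(4-methyl-3-oxopentyl)-7-oxo-2,3,4,7-tetrahydrooxepin-2-yl with the (2E) enoate-phosphonate chain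
Conditions: xylenes, BHT, 150 °C, sealed tube
Reagents that add atoms: none (CO2 is lost)
Why: Carroll rearrangement, a [3,3]-sigmatropic decarboxylative Claisen. The ester-enol C=C adds to the exocyclic methylene through a chair transition state and the double bond moves into the ring. This forms the Cd–Ce bond and the endocyclic C2a=Cf alkene with the ester cis to Cg, as the lactone requires. The β-keto acid then loses CO2. The Cf stereocentre is erased and Cq is unaffected.

**Step 11**
Reactants: **16**
Product: **17** Sarcrassin D
Conditions: KHMDS (1.5 equiv), 18-crown-6, THF, −78 °C → rt, 2 mM, substrate added by syringe pump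
Reagents that add atoms: none (diethyl phosphate is lost)
Why: Intramolecular HWE macrocyclisation. The vinylogous phosphonate carbanion attacks the isopropyl ketone at its α-carbon and eliminates (EtO)2PO2−, closing the 14-membered ring and forming the Cb=Cc alkene. The bulky isopropyl group is expected to end up trans to the dienyl chain. The C1=Ca geometry is already fixed from step 5.

## Compound list
1 | (S)-linalool | C=C[C@@](C)(O)CCC=C(C)C | starting material
2 | (3S)-3-hydroxy-3,7-dimethyloct-6-en-2-one | CC(=O)[C@@](C)(O)CCC=C(C)C | intermediate
3 | methyl 2-(bromomethyl)acrylate | C=C(CBr)C(=O)OC | starting material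
4 | methyl (6S)-6-hydroxy-6,10-dimethyl-2-methylidene-5-oxoundec-9-enoate | COC(=O)C(=C)CCC(=O)[C@@](C)(O)CCC=C(C)C | intermediate
5 | methyl (5R,6S)-5,6-dihydroxy-6,10-dimethyl-2-methylideneundec-9-enoate | COC(=O)C(=C)CC[C@@H](O)[C@@](C)(O)CCC=C(C)C | intermediate
6 | acetic anhydride | CC(=O)OC(C)=O | starting material
7 | methyl (5R,6S)-5-acetoxy-6-hydroxy-6,10-dimethyl-2-methylideneundec-9-enoate | COC(=O)C(=C)CC[C@@H](OC(C)=O)[C@@](C)(O)CCC=C(C)C | intermediate
8 | diethyl allylphosphonate | C=CCP(=O)(OCC)OCC | starting material
9 | cross-metathesis product (2E; 3R,4S) | COC(=O)/C(=C/CP(=O)(OCC)OCC)CC[C@@H](OC(C)=O)[C@@](C)(O)CCC=C(C)C | intermediate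
10 | acryloyl chloride | C=CC(=O)Cl | starting material
11 | Cq-acrylate of 9 | COC(=O)/C(=C/CP(=O)(OCC)OCC)CC[C@@H](OC(C)=O)[C@@](C)(OC(=O)C=C)CCC=C(C)C | intermediate
12 | aldehyde (Cq–CH2CH2CHO) | COC(=O)/C(=C/CP(=O)(OCC)OCC)CC[C@@H](OC(C)=O)[C@@](C)(OC(=O)C=C)CCC=O | intermediate
13 | 7-membered α-methylene-β-hydroxy lactone (Cf-OH epimeric mixture) | COC(=O)/C(=C/CP(=O)(OCC)OCC)CC[C@@H](OC(C)=O)[C@]1(C)CCC(O)C(=C)C(=O)O1 | intermediate
14 | methyl isobutyrylacetate | CC(C)C(=O)CC(=O)OC | starting material
15 | β-ketoester of 13 | COC(=O)/C(=C/CP(=O)(OCC)OCC)CC[C@@H](OC(C)=O)[C@]1(C)CCC(OC(=O)CC(=O)C(C)C)C(=C)C(=O)O1 | intermediate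
16 | Carroll product (lactone-ketone) | COC(=O)/C(=C/CP(=O)(OCC)OCC)CC[C@@H](OC(C)=O)[C@]1(C)CCC=C(CCC(=O)C(C)C)C(=O)O1 | intermediate
17 | Sarcrassin D | COC(=O)/C1=C/C=C(/C(C)C)CCC2=CCC[C@](C)(OC2=O)[C@H](OC(C)=O)CC1 | target

## Totals
Total steps: 11. Longest linear sequence: 11 (all from **1**).

## Three steps most likely to fail
1. **Step 11 (macro-HWE on a hindered ketone).** The risks are low reactivity, oligomerisation and E/Z mixtures at Cb=Cc.
   Fallback (changes approach): keep the α-methylene ester instead of doing the cross-metathesis and protect it as its thiol adduct through steps 6–10. After the Carroll step, convert the ketone to the (E)-vinyl iodide (Ph3P=CHI) and close the ring by intramolecular Heck.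
2. **Step 8 (intramolecular MBH to a 7-membered lactone).** Medium-ring IMBH is slow and competes with dimerisation.
   Fallback (changes approach): use the 2-iodoacrylate ester and close by intramolecular Nozaki–Hiyama–Kishi (CrCl2/NiCl2) of the vinyl iodide onto the aldehyde, giving the same α-methylene-β-hydroxy lactone.
3. **Step 3 (diastereoselectivity at C4′, since Me and the alkyl chain on Cq are similar in size).**
   Fallback (changes approach): cross-metathesis of linalool with allyl TBS ether gives the (E)-alkene. Follow with Cq–OH-directed VO(acac)2/TBHP epoxidation and regioselective hydride opening at C3′, then separate any C4′ epimer after acetylation.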